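Readings and results are simulated on assumed constants; scatter was added.

Early in the winter run the starting material decays nearly exponentially, so I read a pseudo-first-order constant k between its first and third readings and get 0.382 h⁻¹. Over 10 h that shrinks the starting material by a factor of 45.6. This gives my first extreme: at a low charge c, the product at the end equals the charge, which is a line of slope one on logarithmic axes.

| setting | winter | summer | Wednesday's | Sunday's | Monday's | Thursday's | Saturday's |
|---|---|---|---|---|---|---|---|
| starting material | 0.0039 M | 0.066 M | 0.0060 M | 0.012 M | 0.025 M | 0.050 M | 0.10 M |
| free catalyst | 50 µM | 50 µM | 50 µM | 50 µM | 50 µM | 50 µM | 50 µM |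
| remark | run made earlier | run made earlier |  |  |  |  |  |
| time |  |  | 10 h | 10 h | 10 h | 10 h | 10 h |

| run | time / h | product / % | starting material / % |
|---|---|---|---|
| winter | 0.833 | 24.3 | 75.9 |
| winter | 1.50 | 40.2 | 59.6 |
| winter | 3.00 | 66.5 | 33.2 |
| winter | 5.00 | 85.1 | 14.9 |
| winter | 10.0 | 97.6 | 1.9 |
| summer | 0.833 | 3.4 | 96.6 |
| summer | 1.50 | 4.9 | 94.0 |
| summer | 3.00 | 11.4 | 88.2 |
| summer | 5.00 | 19.6 | 80.8 |
| summer | 10.0 | 39.7 | 60.1 |

(readings scatter by 0.3 percentage points)

- the numbers in the tables scatter with a standard deviation of 0.3 percentage points
- "hardly changes" means that all values lie within two and a half points (for a concentration: within two and a half percent of the largest)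

- [product] at the end for Wednesday's, Sunday's, Monday's, Thursday's, Saturday's, in this order
- how that number moves from the first to the last of them (hardly changes / falls, then rises / rises, then falls / rises all the way / falls all the way)

The summer run shows the other side. Its product forms at 0.00259 M h⁻¹ up to 5.00 h and at 0.00265 M h⁻¹ after it, although its starting material sinks to 60.1%. The winter constant would predict 0.0252 M h⁻¹ at the summer charge, which is more than the summer flask shows. So I suppose that excess starting material holds the catalyst back. My second extreme, which I assume and do not read from the runs, is that the rate goes as the inverse of the charge. The product at the end is then the summer product, 0.0262 M, times the summer charge over c, a line of slope minus one. This is harsher than the level summer rate, so real flasks should stand above it at high charge.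

The two lines cross at the crest charge c*, the geometric mean of the summer product and the summer charge, which is 0.0416 M. I commit to a row that rises, then falls, with a rounded top near c* and Saturday's flask above 0.0173 M.

The forecast, holding that “excess starting material inhibits the catalyst”, gives 0.0058 M, 0.0115 M, 0.022 M, 0.029 M and 0.021 M, so rises, then falls.

The flasks give 0.00588 M, 0.0116 M, 0.0219 M, 0.0277 M and 0.0222 M, so rises, then falls.

    catalyst intermediate B ⇌ free catalyst + product (K = 1.90 M, k = 0.0770 s⁻¹)
    catalyst intermediate A → catalyst intermediate B (k = 0.0410 s⁻¹)
    starting material + catalyst intermediate A ⇌ idle complex, settled at all times (K = 18.0 M⁻¹)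
    starting material + free catalyst → catalyst intermediate A (k = 2.50 M⁻¹ s⁻¹)

The row turns at 0.047 M, which is 1.13 times c*, and Thursday's flask, charged above that turn, ends with 44.5% of its starting material left. Saturday's flask, charged at 2.40 times c*, stands above my inverse line, and at 10.0 h its idle complex holds 44.5% of the catalyst, more than the 6.71% that is free catalyst.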